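**Plan**

1. Retrosynthesis (chromone numbering): the two phenol O–H bonds go back to benzyl ethers. The aryl–oxygen bonds C5–O, C7–O and O1–C8a are then cut in one operation, which leaves a 2,4,6-trifluorophenyl 1,3-diketone and two molecules of benzyl alcohol. The C2–C3 bond of the diketone is cut to an aryl methyl ketone enolate and a C20 acid chloride.
2. Enabling feature: on ring A the oxygens at C8a, C5 and C7 sit ortho, ortho and para to C4a, the carbon that carries the C4 carbonyl. Each can therefore be installed by displacing fluoride from an acyl-activated carbon, and ring A enters as the electrophile.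
3. Forward order: the chain is joined first (C2–C3, C-acylation), ring C (the pyranone) closes through O1–C8a, the C5 and C7 oxygens follow in the same flask from two equivalents of sodium benzyloxide, and hydrogenolysis frees the phenols. Ring A is bought.
4. The enolate partner is the aryl methyl ketone, which has a single enolisable position, so building the diketone raises no regiochemical question.
5. Stereochemistry: the target has no stereocentre and no configured double bond, so nothing has to be set.

Key step: step 3

Assumption: in the key step the first benzyloxide is drawn as entering at C7 (para to C4a, free of the peri contact with the C4 oxygen); if C5 reacts first, the 5-benzyloxy-7-fluoro isomer takes the place of that intermediate and the same product results.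

**Step 1**
Reactants: 1 icosanoic acid
Product: 2 icosanoyl chloride
Conditions: (COCl)2 (1.5 equiv), DMF (cat.), CH2Cl2, 0 °C to rt; evaporate, use crude
Reagents that add atoms: oxalyl chloride, O=C(Cl)C(=O)Cl
Why: Vilsmeier-catalysed conversion of a saturated fatty acid into its acid chloride with oxalyl chloride is general, gives only gaseous by-products and meets no other functional group in the substrate.

**Step 2**
Reactants: 2 icosanoyl chloride; 3 2',4',6'-trifluoroacetophenone [1-(2,4,6-trifluorophenyl)ethanone]
Product: 5 1-(2,4,6-trifluorophenyl)docosane-1,3-dione, via lithium enolate 4 (not isolated)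
Conditions: 3 (2.1 equiv), LiN(SiMe3)2 (2.0 equiv), THF–toluene, −78 °C; then 2 (1.0 equiv) in toluene, −78 to 0 °C; AcOH quench, aq. HCl wash
Reagents that add atoms: none
Why: Claisen-type C-acylation of a preformed lithium ketone enolate with an acid chloride should work here because 3 has a single enolisable position, the lithium counter-ion in a weakly polar medium favours reaction at carbon, the second equivalent of enolate deprotonates the more acidic diketone as it forms and so stops a second acylation (the volatile excess of 3 is recovered), and the temperature is too low for the lithium diketonate to displace an ortho fluoride.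

**Step 3**
Reactants: 5 1-(2,4,6-trifluorophenyl)docosane-1,3-dione; 6 benzyl alcohol (as NaOCH2Ph, the source of the first of the two benzyloxy groups)
Product: 10 5,7-bis(benzyloxy)-2-nonadecylchromone, via sodium diketonate 7 (not isolated), via 5,7-difluoro-2-nonadecylchromone 8 (not isolated), via 7-benzyloxy-5-fluoro-2-nonadecylchromone 9 (not isolated)
Conditions: NaH (1.05 equiv), dry DMF, 0 °C then 50 °C until 5 is consumed; then NaOCH2Ph (2.6 equiv, made beforehand from 6 and NaH in THF), 70 °C; aq. NH4Cl
Reagents that add atoms: sodium benzyloxide (a second molar equivalent, prepared from 6 and NaH; source of the second benzyloxy group), [Na+].[O-]Cc1ccccc1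
Why: NaH turns 5 into the chelated Z sodium diketonate 7, whose distal oxygen (on the chain-bearing carbon, the future O1) adds to C8a; the Meisenheimer anion carries its charge on C4a and from there on the C4 carbonyl oxygen, is helped inductively by the two remaining fluorines (both meta to C8a), and loses fluoride to give 8. The closest known reaction types are the base-mediated cyclisation of 1-(2-fluoroaryl)-1,3-diketones to chromones and the alkoxide displacement of fluoride from 5- and 7-fluorochromones, here simply run one after the other in one flask. Ring C closes in a six-membered mode which, counted against the carbonyl-conjugated C4a–C8a bond that lies inside the new ring, is a favoured 6-endo-trig oxa-Michael addition followed by elimination; attack through the central carbon or through the aryl-ketone oxygen would give four-membered rings and should not compete. No stereocentre is formed. In 8 the ring oxygen on C8a is meta to both C5 and C7 and does not feed electron density to them, while the C4 carbonyl (ortho to C5 and para to C7 through C4a) still stabilises both Meisenheimer anions, so NaOCH2Ph should replace the two fluorides in turn, one molar equivalent of benzyloxide for each, the second more slowly and therefore with heating. The selectivity needed is ring closure before any alkoxide can attack the ortho fluorides or cleave the diketone by retro-Claisen reaction; it is secured by the order of addition (the diketonate is formed and cyclised before benzyloxide is present) and by the symmetry of the 2,4,6-trifluorophenyl ring, which makes the two ortho fluorides identical.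

**Step 4**
Reactants: 10 5,7-bis(benzyloxy)-2-nonadecylchromone
Product: 11 5,7-dihydroxy-2-nonadecylchromone
Conditions: H2 (1 atm), 10% Pd/C, THF–MeOH, rt; stop after uptake of two equivalents
Reagents that add atoms: none
Why: Hydrogenolysis of aryl benzyl ethers over Pd/C at one atmosphere is much faster than reduction of the C2–C3 double bond of a chromone (a vinylogous ester), so both ethers should be cleaved to toluene while the pyranone, the ketone and the alkyl chain stay untouched.

**Compound list**

1 | icosanoic acid | CCCCCCCCCCCCCCCCCCCC(=O)O | starting material
2 | icosanoyl chloride | CCCCCCCCCCCCCCCCCCCC(=O)Cl | intermediate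
3 | 2',4',6'-trifluoroacetophenone | CC(=O)c1c(F)cc(F)cc1F | starting material
4 | lithium 1-(2,4,6-trifluorophenyl)ethen-1-olate (lithium enolate of 3) | [Li+].[O-]C(=C)c1c(F)cc(F)cc1F | intermediate
5 | 1-(2,4,6-trifluorophenyl)docosane-1,3-dione | CCCCCCCCCCCCCCCCCCCC(=O)CC(=O)c1c(F)cc(F)cc1F | intermediate
6 | benzyl alcohol | OCc1ccccc1 | starting material
7 | sodium (Z)-1-oxo-1-(2,4,6-trifluorophenyl)docos-2-en-3-olate (sodium diketonate of 5) | CCCCCCCCCCCCCCCCCCC/C([O-])=C/C(=O)c1c(F)cc(F)cc1F.[Na+] | intermediate
8 | 5,7-difluoro-2-nonadecylchromone | CCCCCCCCCCCCCCCCCCCc1cc(=O)c2c(F)cc(F)cc2o1 | intermediate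
9 | 7-(benzyloxy)-5-fluoro-2-nonadecylchromone | CCCCCCCCCCCCCCCCCCCc1cc(=O)c2c(F)cc(OCc3ccccc3)cc2o1 | intermediate
10 | 5,7-bis(benzyloxy)-2-nonadecylchromone | CCCCCCCCCCCCCCCCCCCc1cc(=O)c2c(OCc3ccccc3)cc(OCc3ccccc3)cc2o1 | intermediate
11 | 5,7-dihydroxy-2-nonadecylchromone | CCCCCCCCCCCCCCCCCCCc1cc(=O)c2c(O)cc(O)cc2o1 | target

**Totals**

Total step count: 4. Longest linear sequence: 4 steps (1 → 2 → 5 → 10 → 11).

**Steps most likely to fail**

Step 3. The second fluoride displacement may stall, because the first benzyloxy group donates into the C4 carbonyl and weakens its activation. Benzyloxide may also add at C2 and open the pyranone ring, and adventitious hydroxide may form a phenoxide that shuts down further substitution. The fallback gives up the electrophilic ring A and builds the chromone by the Baker–Venkataraman sequence with the ring-A oxygens already in place. It sets out from 2 and comes back to the route at 10. Commercial 2',4',6'-trihydroxyacetophenone is benzylated on its two non-chelated hydroxyls (benzyl bromide, K2CO3, DMF) to give 2',4'-bis(benzyloxy)-6'-hydroxyacetophenone F1. The remaining phenol is acylated with 2 (K2CO3, acetone, reflux) to give 2-acetyl-3,5-bis(benzyloxy)phenyl icosanoate F2. Base (KOC(CH3)3, THF) then moves the acyl group from oxygen to the acetyl carbon to give 1-[2,4-bis(benzyloxy)-6-hydroxyphenyl]docosane-1,3-dione F3. Acid-catalysed cyclodehydration (cat. H2SO4, AcOH, 60 °C) should close ring C to 10.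

Step 2. Acylation may take place on the enolate oxygen instead of carbon, or the base may deprotonate the aliphatic acid chloride at its α-carbon and divert it into ketene self-condensation. The fallback reverses the roles of the two partners so that the acid chloride has no α-hydrogen. It sets out from 1 and comes back at 5. Icosanoic acid 1 is treated with CH3Li (2.2 equiv, THF, 0 °C, inverse quench into aqueous acid) to give henicosan-2-one F4. Deprotonation at the methyl group with LiN(i-Pr)2 at −78 °C gives the kinetic lithium henicos-1-en-2-olate F5 (two equivalents), which is C-acylated with commercial 2,4,6-trifluorobenzoyl chloride to give 5.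

Step 4. The C2–C3 double bond of the pyranone may be reduced along with the benzyl ethers, or cleavage may stay incomplete because the long-chain substrate and product are poorly soluble and coat the catalyst. The fallback replaces reduction by Lewis-acid dealkylation. It sets out from 10 and comes back at 11 directly, and it makes no new compound (entry F0). BCl3 with pentamethylbenzene as cation scavenger (CH2Cl2, −78 to 0 °C) should cleave both benzyl ethers, the chelated C5 ether first, and with no hydrogen present the enone cannot be reduced.

**Further compounds**

F1 | step 3 | 2',4'-bis(benzyloxy)-6'-hydroxyacetophenone | CC(=O)c1c(O)cc(OCc2ccccc2)cc1OCc1ccccc1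
F2 | step 3 | 2-acetyl-3,5-bis(benzyloxy)phenyl icosanoate | CCCCCCCCCCCCCCCCCCCC(=O)Oc1cc(OCc2ccccc2)cc(OCc2ccccc2)c1C(C)=O
F3 | step 3 | 1-[2,4-bis(benzyloxy)-6-hydroxyphenyl]docosane-1,3-dione | CCCCCCCCCCCCCCCCCCCC(=O)CC(=O)c1c(O)cc(OCc2ccccc2)cc1OCc1ccccc1
F4 | step 2 | henicosan-2-one | CCCCCCCCCCCCCCCCCCCC(C)=O
F5 | step 2 | lithium henicos-1-en-2-olate | [Li+].[O-]C(=C)CCCCCCCCCCCCCCCCCCC
F0 | step 4 | none | none
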